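The ring-fusion bond C5–C10 and the C4–O formate bond of the eudesmane are disconnected together. This unfolds rings A and B into a ten-membered (E,E)-germacra-1(10),4,7(11)-trien-8-one that carries the C3 oxygen as a bulky silyl ether. In formic acid this trienone should be protonated at C1, close across the ring and take up formate at C4, so that C4, C5 and C10 are set relative to C3 in one operation. The feature exploited is the trans-fused decalin in which the C4–O bond is antiperiplanar to the C5–C10 bond, next to the untouched C7=C11–C8=O enone. The precursor is reached from germacrone; the (2S,3S)-epoxy ester is attached last.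

Key step: step 5

Remark: eudesmane numbering is used throughout (ring A = C1–C5 and C10, ring B = C5–C10); the given structures are mutually consistent (C3 is S in precursor, product and target, the decalin is 4S,5R,10R, the oxirane ester is 2S,3S with methyl and carboxyl cis) and none was changed; the tert-butyldiphenylsilyl ether is kept at O3 because it survives formic acid and cannot bridge to C4 as an acyl group would; racemic alcohol 2 is drawn without a descriptor at C3.

Step 1
Reactants: 1 germacrone
Product: 2 (±)-3-hydroxygermacrone
Conditions: SeO2 (0.5 equiv), t-BuOOH (2 equiv, anhydrous), CH2Cl2, 0 °C → rt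
Reagents that add atoms: selenium dioxide, O=[Se]=O (oxygen carrier, restored by tert-butyl hydroperoxide, CC(C)(C)OO)
Why: Selenium dioxide allylic hydroxylation (ene reaction, then [2,3]-sigmatropic shift) should engage the most electron-rich alkene C4=C5 (the 1(10)-alkene is deactivated by the β-carbonyl, the enone alkene is electron-poor) and return oxygen to the ring CH2 on its disubstituted terminus trans to C6, that is C3, with the E geometry restored; C3 forms as a racemate, which does not matter because step 2 makes it trigonal.

Step 2
Reactants: 2 (±)-3-hydroxygermacrone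
Product: 3 (1(10)E,4E)-germacra-1(10),4,7(11)-triene-3,8-dione
Conditions: Dess–Martin periodinane, pyridine, CH2Cl2, 0 °C
Reagents that add atoms: none
Why: Dess–Martin oxidation of the secondary allylic alcohol under buffered, non-acidic conditions should leave the acid- and base-sensitive 1,5-diene and the β,γ-unsaturated C8 ketone untouched and removes the uncontrolled C3 centre.

Step 3
Reactants: 3 (1(10)E,4E)-germacra-1(10),4,7(11)-triene-3,8-dione
Product: 4 (3S)-3-hydroxygermacrone
Conditions: (R)-Me-CBS oxazaborolidine [(R)-1-methyl-3,3-diphenyltetrahydro-1H,3H-pyrrolo[1,2-c][1,3,2]oxazaborole, 0.2 equiv], catecholborane (1.2 equiv), toluene, −78 °C; then MeOH, pH 7 buffer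
Reagents that add atoms: none
Why: Corey–Bakshi–Shibata reduction: the C3 carbonyl (between a CH2 and the trisubstituted alkenyl carbon C4) is less hindered than the C8 carbonyl next to the tetrasubstituted C7 and should react first at low temperature, and with the alkenyl side as the large group the (R)-catalyst delivers hydride to the face that gives the (S)-alcohol.

Step 4
Reactants: 4 (3S)-3-hydroxygermacrone
Product: 5 (3S)-3-(tert-butyldiphenylsilyloxy)germacrone
Conditions: TBDPSCl, imidazole, DMAP (cat.), DMF, rt
Reagents that add atoms: tert-butyl(chloro)diphenylsilane, CC(C)(C)[Si](Cl)(c1ccccc1)c1ccccc1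
Why: Standard silylation of a secondary alcohol under weakly basic conditions that neither enolise C9 nor isomerise the diene; C3 is not touched.

Step 5
Reactants: 5 (3S)-3-(tert-butyldiphenylsilyloxy)germacrone; 6 formic acid
Product: 7 (3S,4S,5R,10R)-3-(tert-butyldiphenylsilyloxy)-4-formyloxyeudesm-7(11)-en-8-one (3β-silyloxy-4α-formyloxy-5αH)
Conditions: HCO2H (98%)/CH2Cl2 1:1, 0 °C → rt
Reagents that add atoms: formic acid (compound 6), OC=O
Why: Formic acid protonates C1 of the 1(10)-alkene while C5 of the 4,5-alkene, facing it across the ring in the crossed chair–chair conformer, bonds to C10 and a solvent molecule adds to C4 from the outer face, a cation–alkene cyclisation with antiperiplanar addition across both E-alkenes. The closest known reaction is the acid-mediated transannular cyclisation of germacrone and other germacra-1(10),4-dienes to 4-oxygenated eudesmanes. The C5–C10 bond turns the ten-membered ring into two six-membered rings, 6-endo-trig with respect to ring A (C4 stays in the ring) and 6-exo-trig with respect to ring B, both transannular. C10 (axial β-methyl) and C5 (α-hydrogen) follow from the E geometry of the two alkenes in the chair-like array, which gives the trans fusion; C4 follows from anti capture (equatorial formate, axial methyl); all three are tied to C3 if the reacting conformer is the one with the silyloxy group pseudo-equatorial on the ring periphery. The step needs chemoselectivity for the isolated alkenes, which the electron-poor 7(11)-en-8-one provides because it is not protonated on carbon, and capture at C4 before a 1,2-hydride shift from C3, which is favoured by the solvent-level concentration of the nucleophile and by the acid-stable, non-participating silyl ether.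

Step 6
Reactants: 7 (3S,4S,5R,10R)-3-(tert-butyldiphenylsilyloxy)-4-formyloxyeudesm-7(11)-en-8-one
Product: 8 3β-hydroxy-4α-formyloxyeudesm-7(11)-en-8-one
Conditions: HF·pyridine, pyridine, THF, 0 °C → rt
Reagents that add atoms: none
Why: Fluoride cleavage of the Si–O bond under weakly acidic, buffered conditions generates no alkoxide, so the tertiary formate should neither migrate from O4 to O3 nor be hydrolysed, and no stereocentre is touched.

Step 7
Reactants: 9 angelic acid
Product: 10 (Z)-2-methylbut-2-en-1-ol
Conditions: LiAlH4, Et2O, 0 °C
Reagents that add atoms: none
Why: Lithium aluminium hydride reduction of the carboxylic acid to the primary allylic alcohol at low temperature should keep the Z geometry of the trisubstituted alkene and not reduce the C=C bond.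

Step 8
Reactants: 10 (Z)-2-methylbut-2-en-1-ol
Product: 11 [(2R,3S)-2,3-dimethyloxiran-2-yl]methanol
Conditions: Ti(OiPr)4 (cat.), diethyl D-(−)-tartrate, t-BuOOH, 4 Å molecular sieves, CH2Cl2, −20 °C
Reagents that add atoms: tert-butyl hydroperoxide, CC(C)(C)OO
Why: Sharpless asymmetric epoxidation: with the D-(−)-tartrate the titanium-bound peroxide is delivered to the face of the Z-allylic alcohol that gives the (2R,3S)-epoxy alcohol, and the Z geometry fixes the cis relation of the C3 methyl and the hydroxymethyl group.

Step 9
Reactants: 11 [(2R,3S)-2,3-dimethyloxiran-2-yl]methanol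
Product: 13 (2S,3S)-2,3-dimethyloxirane-2-carboxylic acid, via epoxy aldehyde 12 (not isolated)
Conditions: RuCl3·xH2O (cat.), NaIO4, MeCN/EtOAc/H2O, rt
Reagents that add atoms: water, O (the second carboxyl oxygen enters through the aldehyde hydrate)
Why: Ruthenium tetroxide, generated catalytically from RuCl3 and NaIO4, oxidises the primary alcohol through the aldehyde hydrate to the acid without opening the oxirane or touching either stereocentre (the C2 descriptor changes from R to S only because the priorities change).

Step 10
Reactants: 8 3β-hydroxy-4α-formyloxyeudesm-7(11)-en-8-one; 13 (2S,3S)-2,3-dimethyloxirane-2-carboxylic acid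
Product: 15 3β-[(2S,3S)-2,3-dimethyloxirane-2-carbonyloxy]-4α-formyloxyeudesm-7(11)-en-8-one (CNP0216170.2), via mixed anhydride 14 (not isolated)
Conditions: 13, 2,4,6-trichlorobenzoyl chloride, Et3N, THF, rt; then 8, DMAP, toluene, rt
Reagents that add atoms: none
Why: Yamaguchi esterification: DMAP attacks the mixed anhydride at the aliphatic carbonyl and the acylpyridinium acylates the equatorial C3 hydroxyl with retention at C3; the acid has no α-hydrogen to epimerise, and short exposure to amine base limits formyl migration.

Compound list
1 | germacrone, (1(10)E,4E)-germacra-1(10),4,7(11)-trien-8-one | CC(C)=C1C/C=C(\C)CC/C=C(\C)CC1=O | starting material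
2 | (±)-3-hydroxygermacrone, racemic at C3 | CC(C)=C1C/C=C(\C)C(O)C/C=C(\C)CC1=O | intermediate
3 | (1(10)E,4E)-germacra-1(10),4,7(11)-triene-3,8-dione | CC(C)=C1C/C=C(\C)C(=O)C/C=C(\C)CC1=O | intermediate
4 | (3S)-3-hydroxygermacrone | CC(C)=C1C/C=C(\C)[C@@H](O)C/C=C(\C)CC1=O | intermediate
5 | (3S)-3-(tert-butyldiphenylsilyloxy)germacrone | CC(C)=C1C/C=C(\C)[C@@H](O[Si](c2ccccc2)(c2ccccc2)C(C)(C)C)C/C=C(\C)CC1=O | intermediate
6 | formic acid | OC=O | starting material
7 | (3S,4S,5R,10R)-3-(tert-butyldiphenylsilyloxy)-4-formyloxyeudesm-7(11)-en-8-one | CC(C)=C1C[C@@H]2[C@](C)(CC[C@H](O[Si](c3ccccc3)(c3ccccc3)C(C)(C)C)[C@@]2(C)OC=O)CC1=O | intermediate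
8 | (3S,4S,5R,10R)-3-hydroxy-4-formyloxyeudesm-7(11)-en-8-one | CC(C)=C1C[C@@H]2[C@](C)(CC[C@H](O)[C@@]2(C)OC=O)CC1=O | intermediate
9 | angelic acid, (Z)-2-methylbut-2-enoic acid | C/C=C(/C)C(O)=O | starting material
10 | (Z)-2-methylbut-2-en-1-ol | C/C=C(/C)CO | intermediate
11 | [(2R,3S)-2,3-dimethyloxiran-2-yl]methanol | OC[C@@]1(C)O[C@H]1C | intermediate
12 | (2S,3S)-2,3-dimethyloxirane-2-carbaldehyde (not isolated) | O=C[C@@]1(C)O[C@H]1C | intermediate
13 | (2S,3S)-2,3-dimethyloxirane-2-carboxylic acid | OC(=O)[C@@]1(C)O[C@H]1C | intermediate
14 | (2S,3S)-2,3-dimethyloxirane-2-carboxylic 2,4,6-trichlorobenzoic anhydride (not isolated) | O=C(OC(=O)[C@@]1(C)O[C@H]1C)c1c(Cl)cc(Cl)cc1Cl | intermediate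
15 | (3S,4S,5R,10R)-4-formyloxy-8-oxoeudesm-7(11)-en-3-yl (2S,3S)-2,3-dimethyloxirane-2-carboxylate | CC(C)=C1C[C@@H]2[C@](C)(CC[C@H](OC(=O)[C@@]3(C)O[C@H]3C)[C@@]2(C)OC=O)CC1=O | target

Total step count: 10. Longest linear sequence: 7 (steps 1–6 and 10).

Steps most likely to fail

Step 5 (key step). The C4 cation may be intercepted too slowly by the weakly nucleophilic formic acid. A 1,2-hydride shift from C3 with loss of the silyl group, proton loss to alkenes, or cyclisation through the conformer with a pseudo-axial silyloxy group could then compete. The fallback separates ring closure from formate installation. It sets out from 5: hydrative cyclisation in dilute aqueous acid (HClO4 in acetone–water, 0 °C), where water at high concentration is the trap, should give 3β-(tert-butyldiphenylsilyloxy)-4α-hydroxyeudesm-7(11)-en-8-one F1. Formylation of the tertiary alcohol with acetic formic anhydride and pyridine returns to the route at 7.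

Step 1. Hydrogen may be abstracted from the vinylic methyl groups C15 or C14 instead of C3, because the ten-membered ring holds the C3–H bonds poorly aligned with the π system; this is the likelier outcome for a ten-membered E-alkene. Attack at C9 and loss of the E geometry in the [2,3] shift are further risks. The fallback replaces the ene reaction by enzymatic C–H hydroxylation. It sets out from 1: whole-cell hydroxylation with a fungal culture or an engineered cytochrome P450 monooxygenase, screened for the C3 allylic position, would give 2, where the route is rejoined. Either enantiomer of 2 serves, because step 2 erases C3. No new compound is made (F0).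

Step 3. The C8 carbonyl may be reduced in competition, or enantioselection may be incomplete on a twisted medium-ring enone. The fallback replaces oxidation and asymmetric reduction by enzymatic kinetic resolution. It sets out from racemic 2: lipase-catalysed acylation (Pseudomonas cepacia lipase, vinyl acetate, tert-butyl methyl ether) should convert the R enantiomer into (R)-3-acetoxygermacrone F2 and leave the (S)-alcohol, which is compound 4, where the route is rejoined. Steps 2 and 3 are then not needed.

Further compounds
F1 | step 5 | (3S,4S,5R,10R)-3-(tert-butyldiphenylsilyloxy)-4-hydroxyeudesm-7(11)-en-8-one | CC(C)=C1C[C@@H]2[C@](C)(CC[C@H](O[Si](c3ccccc3)(c3ccccc3)C(C)(C)C)[C@@]2(C)O)CC1=O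
F0 | step 1 | none | none
F2 | step 3 | (3R)-3-acetoxygermacrone | CC(C)=C1C/C=C(\C)[C@H](OC(C)=O)C/C=C(\C)CC1=O
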